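**Plan**

- Retrosynthesis: the ester C–O bonds at C4 and C6 are cut first, then the C2–CH2OH bond (Morita–Baylis–Hillman). The C2=C3 alkene is traced to a C3 carbinol and the ring C2–C3 bond is cut (aldol), which unravels the carbocycle to a methyl 6-deoxyhex-5-enopyranoside. Its isopropyl–carbon bond leads back to a 2,3-anhydro sugar.
- Enabling feature: the C1 ketone, C2 and C3, together with the all-cis C4–O / C5–isopropyl / C6–O triad, match sugar C5, C6, C1 and O2 / C3 branch / O4 of a D-allo-configured pyranoside.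
- Forward: methyl α-D-glucopyranoside → 4,6-acetal → 2,3-anhydromannoside → diaxial opening by an isopropyl copper reagent → oxidation/reduction at sugar C2 → 4-O-PMB 6-iodide → 5-ene. The cyclohexanone, the only ring of the target, closes in step 10. Enone formation, hydroxymethylation and two esterifications follow; the hydroxytiglic acid is made separately in two steps.
- Stereochemistry: C6 is sugar C4 of D-glucose, C5 comes from anti opening of the β-epoxide (step 3), C4 from β-face hydride delivery (step 5). The Z enoate comes from angelic acid and the E enoate from a stabilised-ylide Wittig reaction.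

Key step: step 10

Remark: ring atoms are numbered C1 (C=O), C2 (CH2OH-bearing), C3 (=CH), C4 (angelate), C5 (isopropyl), C6 (hydroxytiglate), and pyranose atoms are called sugar C1–C6. The carbinol formed in step 10 and the hemiketal centre of 13 are drawn as the expected epimers; neither centre survives into the target.

**Route**

Step 1
Reactants: 1 methyl α-D-glucopyranoside
Product: 2 methyl 4,6-O-[(R)-4-methoxybenzylidene]-α-D-glucopyranoside
Conditions: 4-MeOC6H4CH(OMe)2, CSA (cat.), DMF, 55 °C, 200 mbar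
Reagents that add atoms: 4-methoxybenzaldehyde dimethyl acetal, COc1ccc(C(OC)OC)cc1
Why: Acid-catalysed transacetalisation under thermodynamic control should give the trans-fused 1,3-dioxane across O4 and O6 with the aryl group equatorial, which fixes the acetal carbon as R.

Step 2
Reactants: 2 methyl 4,6-O-[(R)-4-methoxybenzylidene]-α-D-glucopyranoside
Product: 4 methyl 2,3-anhydro-4,6-O-[(R)-4-methoxybenzylidene]-α-D-mannopyranoside, via 2-O-tosylate 3 (not isolated)
Conditions: NaH (2.5 equiv), N-tosylimidazole (1.1 equiv), DMF, 0 °C → rt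
Reagents that add atoms: none
Why: The more acidic 2-hydroxyl should be sulfonylated first and the neighbouring 3-alkoxide then displaces the sulfonate in an intramolecular SN2 epoxide closure (Williamson type), which inverts sugar C2 and places the oxirane on the β-face.

Step 3
Reactants: 4 methyl 2,3-anhydro-4,6-O-[(R)-4-methoxybenzylidene]-α-D-mannopyranoside; 5 isopropylmagnesium chloride (4 equiv)
Product: 6 methyl 3-deoxy-3-C-isopropyl-4,6-O-[(R)-4-methoxybenzylidene]-α-D-altropyranoside
Conditions: CuI (0.2 equiv), THF, −30 → 0 °C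
Reagents that add atoms: none
Why: Copper-catalysed Grignard opening of the conformationally locked epoxide should follow the Fürst–Plattner trans-diaxial rule, so the isopropyl group enters at sugar C3 from the α-face with inversion and sets that centre cis to O4.

Step 4
Reactants: 6 methyl 3-deoxy-3-C-isopropyl-4,6-O-[(R)-4-methoxybenzylidene]-α-D-altropyranoside
Product: 7 methyl 3-deoxy-3-C-isopropyl-4,6-O-[(R)-4-methoxybenzylidene]-α-D-ribo-hexopyranosid-2-ulose
Conditions: Dess–Martin periodinane, pyridine, CH2Cl2, 0 °C → rt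
Reagents that add atoms: none
Why: Dess–Martin oxidation of the axial alcohol under buffered conditions should give the ketone without epimerising sugar C3, whose equatorial hydrogen lies near the carbonyl plane of the locked chair and is poorly aligned for enolisation.

Step 5
Reactants: 7 methyl 3-deoxy-3-C-isopropyl-4,6-O-[(R)-4-methoxybenzylidene]-α-D-ribo-hexopyranosid-2-ulose
Product: 8 methyl 3-deoxy-3-C-isopropyl-4,6-O-[(R)-4-methoxybenzylidene]-α-D-allopyranoside
Conditions: NaBH4, MeOH/CH2Cl2, −40 → −20 °C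
Reagents that add atoms: none
Why: Borohydride reduction should occur from the β-face because the α-face is screened by the axial anomeric methoxyl and the axial isopropyl group, so the new hydroxyl at sugar C2 is equatorial and cis to the isopropyl group (net inversion of C2 by oxidation–reduction).

Step 6
Reactants: 8 methyl 3-deoxy-3-C-isopropyl-4,6-O-[(R)-4-methoxybenzylidene]-α-D-allopyranoside
Product: 9 methyl 2-O-(tert-butyldimethylsilyl)-3-deoxy-3-C-isopropyl-4,6-O-[(R)-4-methoxybenzylidene]-α-D-allopyranoside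
Conditions: TBSCl, imidazole, DMAP (cat.), DMF, 50 °C
Reagents that add atoms: tert-butyldimethylsilyl chloride, CC(C)(C)[Si](C)(C)Cl
Why: Imidazole-mediated silylation (Corey conditions) of the only free hydroxyl is basic and should leave the acid-labile aryl acetal untouched.

Step 7
Reactants: 9 methyl 2-O-(tert-butyldimethylsilyl)-3-deoxy-3-C-isopropyl-4,6-O-[(R)-4-methoxybenzylidene]-α-D-allopyranoside
Product: 10 methyl 2-O-(tert-butyldimethylsilyl)-3-deoxy-3-C-isopropyl-4-O-(4-methoxybenzyl)-α-D-allopyranoside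
Conditions: i-Bu2AlH (1 M in toluene), toluene, −20 → 0 °C; aqueous Rochelle salt work-up
Reagents that add atoms: none
Why: In this reductive acetal opening the aluminium hydride should bind the less hindered O6, the C–O6 bond breaks and hydride is delivered to the oxocarbenium ion, which leaves the PMB ether on O4 and frees the primary hydroxyl.

Step 8
Reactants: 10 methyl 2-O-(tert-butyldimethylsilyl)-3-deoxy-3-C-isopropyl-4-O-(4-methoxybenzyl)-α-D-allopyranoside
Product: 11 methyl 2-O-(tert-butyldimethylsilyl)-3,6-dideoxy-6-iodo-3-C-isopropyl-4-O-(4-methoxybenzyl)-α-D-allopyranoside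
Conditions: I2, PPh3, imidazole, toluene, 60 °C
Reagents that add atoms: iodine, [I][I]
Why: Appel-type iodination (Garegg–Samuelsson conditions) converts the primary alcohol through its alkoxyphosphonium salt by SN2 displacement and touches no stereocentre.

Step 9
Reactants: 11 methyl 2-O-(tert-butyldimethylsilyl)-3,6-dideoxy-6-iodo-3-C-isopropyl-4-O-(4-methoxybenzyl)-α-D-allopyranoside
Product: 12 methyl 2-O-(tert-butyldimethylsilyl)-3,6-dideoxy-3-C-isopropyl-4-O-(4-methoxybenzyl)-α-D-ribo-hex-5-enopyranoside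
Conditions: KOt-Bu, THF, 0 °C → rt
Reagents that add atoms: none
Why: E2 dehydroiodination of the primary iodide with a hindered alkoxide should give the exocyclic enol ether, the usual entry to 6-deoxyhex-5-enopyranosides.

Step 10
Reactants: 12 methyl 2-O-(tert-butyldimethylsilyl)-3,6-dideoxy-3-C-isopropyl-4-O-(4-methoxybenzyl)-α-D-ribo-hex-5-enopyranoside
Product: 15 (2S,3R,4R,5R)-4-[(tert-butyldimethylsilyl)oxy]-5-hydroxy-3-isopropyl-2-[(4-methoxybenzyl)oxy]cyclohexan-1-one, via hemiketal mercurial 13 (not isolated), via keto aldehyde mercurial 14 (not isolated)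
Conditions: Hg(OCOCF3)2 (0.1 equiv), acetone/H2O 4:1, rt
Reagents that add atoms: water, O
Why: Hg(OCOCF3)2 (divalent mercury) should add with water across the electron-rich exocyclic enol ether in the Markovnikov sense, placing mercury on sugar C6 and hydroxyl on sugar C5 (hemiketal 13); the hemiketal opens, methanol leaves the anomeric carbon and the open-chain keto aldehyde mercurial 14 results, whose mercury enolate adds to the aldehyde and returns the mercury salt for the next turnover. The closest known reaction type is the Ferrier carbocyclisation of 6-deoxyhex-5-enopyranosides. The six-membered carbocycle closes by a 6-(enolexo)-exo-trig aldol that forms the ring C2–C3 bond (sugar C6 to sugar C1). The one new stereocentre, the ring C3 carbinol, is set in a chair-like aldol transition state in which the aldehyde oxygen lies anti to the neighbouring silyloxy group (drawn trans to it), and it is of no consequence because step 11 removes it. The step needs enolisation only toward sugar C6 and intact centres at sugar C2 and sugar C4, which flank the two carbonyl groups: the first is secured because mercury already sits on C6, the second by the near-neutral aqueous acetone medium and the fast intramolecular trapping. The all-cis triad is carried through unchanged from 12.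

Step 11
Reactants: 15 (2S,3R,4R,5R)-4-[(tert-butyldimethylsilyl)oxy]-5-hydroxy-3-isopropyl-2-[(4-methoxybenzyl)oxy]cyclohexan-1-one
Product: 17 (4S,5R,6S)-4-[(tert-butyldimethylsilyl)oxy]-5-isopropyl-6-[(4-methoxybenzyl)oxy]cyclohex-2-en-1-one, via mesylate 16 (not isolated)
Conditions: MsCl, Et3N, CH2Cl2, 0 °C → rt
Reagents that add atoms: none
Why: Mesylation of the β-hydroxy ketone followed by E1cB elimination in the same flask should give the conjugated enone from either carbinol epimer, at a temperature too low for the amine to epimerise C6.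

Step 12
Reactants: 17 (4S,5R,6S)-4-[(tert-butyldimethylsilyl)oxy]-5-isopropyl-6-[(4-methoxybenzyl)oxy]cyclohex-2-en-1-one
Product: 18 (4S,5R,6S)-4-[(tert-butyldimethylsilyl)oxy]-2-(hydroxymethyl)-5-isopropyl-6-[(4-methoxybenzyl)oxy]cyclohex-2-en-1-one
Conditions: 37% aq. CH2O, imidazole, THF/1 M aq. NaHCO3, rt
Reagents that add atoms: formaldehyde, C=O
Why: In this Morita–Baylis–Hillman reaction imidazole adds reversibly to C3, the resulting enolate traps formaldehyde at C2 and loss of the catalyst restores the enone, so no stereocentre is formed and the weakly basic medium should leave C6 alone.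

Step 13
Reactants: 18 (4S,5R,6S)-4-[(tert-butyldimethylsilyl)oxy]-2-(hydroxymethyl)-5-isopropyl-6-[(4-methoxybenzyl)oxy]cyclohex-2-en-1-one
Product: 19 (4S,5S,6S)-4-hydroxy-2-(hydroxymethyl)-5-isopropyl-6-[(4-methoxybenzyl)oxy]cyclohex-2-en-1-one
Conditions: 48% aq. HF, MeCN, 0 °C → rt
Reagents that add atoms: none
Why: Fluoride-driven cleavage of the secondary silyl ether under mildly acidic conditions should spare the PMB ether and avoids the basic conditions that could isomerise a γ-hydroxy enone.

Step 14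
Reactants: 19 (4S,5S,6S)-4-hydroxy-2-(hydroxymethyl)-5-isopropyl-6-[(4-methoxybenzyl)oxy]cyclohex-2-en-1-one
Product: 20 (4S,5S,6S)-2-{[(tert-butyldimethylsilyl)oxy]methyl}-4-hydroxy-5-isopropyl-6-[(4-methoxybenzyl)oxy]cyclohex-2-en-1-one
Conditions: TBSCl (1.05 equiv), imidazole, CH2Cl2, −20 → 0 °C
Reagents that add atoms: tert-butyldimethylsilyl chloride, CC(C)(C)[Si](C)(C)Cl
Why: Kinetically controlled silylation should take the unhindered primary allylic hydroxyl and leave the secondary C4 hydroxyl, which is flanked by the cis isopropyl group, free for acylation.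

Step 15
Reactants: 20 (4S,5S,6S)-2-{[(tert-butyldimethylsilyl)oxy]methyl}-4-hydroxy-5-isopropyl-6-[(4-methoxybenzyl)oxy]cyclohex-2-en-1-one; 21 angelic acid (3 equiv)
Product: 23 (4S,5S,6S)-4-(angeloyloxy)-2-{[(tert-butyldimethylsilyl)oxy]methyl}-5-isopropyl-6-[(4-methoxybenzyl)oxy]cyclohex-2-en-1-one, via angelic 2,4,6-trichlorobenzoic anhydride 22 (not isolated)
Conditions: 2,4,6-Cl3C6H2COCl, Et3N, toluene, rt; then 20, 80 °C (no DMAP)
Reagents that add atoms: none
Why: In this Yamaguchi-type mixed-anhydride esterification the alcohol attacks the less hindered angeloyl carbonyl of 22, and leaving out the nucleophilic catalyst is the known way to keep the Z geometry of the angeloyl group.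

Step 16
Reactants: 23 (4S,5S,6S)-4-(angeloyloxy)-2-{[(tert-butyldimethylsilyl)oxy]methyl}-5-isopropyl-6-[(4-methoxybenzyl)oxy]cyclohex-2-en-1-one
Product: 24 (4S,5R,6S)-4-(angeloyloxy)-2-{[(tert-butyldimethylsilyl)oxy]methyl}-6-hydroxy-5-isopropylcyclohex-2-en-1-one
Conditions: DDQ, CH2Cl2/pH 7 phosphate buffer, 0 °C → rt
Reagents that add atoms: none
Why: Oxidative PMB cleavage by DDQ proceeds through the benzylic oxocarbenium ion, which water hydrolyses, under buffered neutral conditions that should not affect the esters, the silyl ether or the electron-poor enone.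

Step 17
Reactants: 25 (tert-butyldimethylsilyloxy)acetaldehyde; 26 ethyl 2-(triphenylphosphoranylidene)propanoate
Product: 27 ethyl (2E)-4-[(tert-butyldimethylsilyl)oxy]-2-methylbut-2-enoate
Conditions: CH2Cl2, rt
Reagents that add atoms: none
Why: A Wittig reaction of the stabilised α-methyl ylide with an aldehyde should give the E-trisubstituted enoate, the tiglate geometry.

Step 18
Reactants: 27 ethyl (2E)-4-[(tert-butyldimethylsilyl)oxy]-2-methylbut-2-enoate
Product: 28 (2E)-4-[(tert-butyldimethylsilyl)oxy]-2-methylbut-2-enoic acid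
Conditions: LiOH, THF/MeOH/H2O, 0 °C → rt; then 1 M HCl to pH 4 at 0 °C
Reagents that add atoms: lithium hydroxide, [Li+].[OH-]
Why: Saponification of the ethyl ester by acyl–oxygen cleavage is routine, and a primary TBS ether should withstand LiOH and a brief mildly acidic work-up.

Step 19
Reactants: 24 (4S,5R,6S)-4-(angeloyloxy)-2-{[(tert-butyldimethylsilyl)oxy]methyl}-6-hydroxy-5-isopropylcyclohex-2-en-1-one; 28 (2E)-4-[(tert-butyldimethylsilyl)oxy]-2-methylbut-2-enoic acid
Product: 30 (4S,5S,6S)-4-(angeloyloxy)-6-{[(2E)-4-[(tert-butyldimethylsilyl)oxy]-2-methylbut-2-enoyl]oxy}-2-{[(tert-butyldimethylsilyl)oxy]methyl}-5-isopropylcyclohex-2-en-1-one, via mixed anhydride 29 (not isolated)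
Conditions: 2,4,6-Cl3C6H2COCl, Et3N, THF, rt; then 24, DMAP (0.3 equiv), toluene, 0 °C → rt
Reagents that add atoms: none
Why: Yamaguchi esterification with DMAP-catalysed acyl transfer should acylate the hindered α-hydroxy ketone at low temperature, and the E enoate is the thermodynamic isomer so no geometric change is expected.

Step 20
Reactants: 30 (4S,5S,6S)-4-(angeloyloxy)-6-{[(2E)-4-[(tert-butyldimethylsilyl)oxy]-2-methylbut-2-enoyl]oxy}-2-{[(tert-butyldimethylsilyl)oxy]methyl}-5-isopropylcyclohex-2-en-1-one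
Product: 31 (4S,5S,6S)-4-(angeloyloxy)-6-{[(2E)-4-hydroxy-2-methylbut-2-enoyl]oxy}-2-(hydroxymethyl)-5-isopropylcyclohex-2-en-1-one (CNP0281432.2)
Conditions: HF·pyridine, pyridine, THF, 0 °C → rt
Reagents that add atoms: none
Why: Buffered HF·pyridine desilylation should remove both primary TBS ethers under mildly acidic conditions that avoid acyl migration, loss of carboxylic acid from the γ-acyloxy enone and isomerisation of the angelate.

**Compound list**

1 | methyl α-D-glucopyranoside | CO[C@H]1O[C@H](CO)[C@@H](O)[C@H](O)[C@H]1O | starting material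
2 | methyl 4,6-O-[(R)-4-methoxybenzylidene]-α-D-glucopyranoside | CO[C@H]1O[C@@H]2CO[C@@H](c3ccc(OC)cc3)O[C@H]2[C@H](O)[C@H]1O | intermediate
3 | methyl 4,6-O-[(R)-4-methoxybenzylidene]-2-O-(4-methylbenzenesulfonyl)-α-D-glucopyranoside (present as its 3-O-sodium alkoxide; not isolated) | CO[C@H]1O[C@@H]2CO[C@@H](c3ccc(OC)cc3)O[C@H]2[C@H](O)[C@H]1OS(=O)(=O)c1ccc(C)cc1 | intermediate
4 | methyl 2,3-anhydro-4,6-O-[(R)-4-methoxybenzylidene]-α-D-mannopyranoside | CO[C@H]1O[C@@H]2CO[C@@H](c3ccc(OC)cc3)O[C@H]2[C@@H]2O[C@H]12 | intermediate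
5 | isopropylmagnesium chloride | CC(C)[Mg]Cl | starting material
6 | methyl 3-deoxy-3-C-isopropyl-4,6-O-[(R)-4-methoxybenzylidene]-α-D-altropyranoside (isopropyl axial, cis to O4; 2-OH axial) | CO[C@H]1O[C@@H]2CO[C@@H](c3ccc(OC)cc3)O[C@H]2[C@@H](C(C)C)[C@@H]1O | intermediate
7 | methyl 3-deoxy-3-C-isopropyl-4,6-O-[(R)-4-methoxybenzylidene]-α-D-ribo-hexopyranosid-2-ulose (isopropyl cis to O4) | CO[C@H]1O[C@@H]2CO[C@@H](c3ccc(OC)cc3)O[C@H]2[C@@H](C(C)C)C1=O | intermediate
8 | methyl 3-deoxy-3-C-isopropyl-4,6-O-[(R)-4-methoxybenzylidene]-α-D-allopyranoside (O2, isopropyl and O4 all cis) | CO[C@H]1O[C@@H]2CO[C@@H](c3ccc(OC)cc3)O[C@H]2[C@@H](C(C)C)[C@H]1O | intermediate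
9 | methyl 2-O-(tert-butyldimethylsilyl)-3-deoxy-3-C-isopropyl-4,6-O-[(R)-4-methoxybenzylidene]-α-D-allopyranoside | CO[C@H]1O[C@@H]2CO[C@@H](c3ccc(OC)cc3)O[C@H]2[C@@H](C(C)C)[C@H]1O[Si](C)(C)C(C)(C)C | intermediate
10 | methyl 2-O-(tert-butyldimethylsilyl)-3-deoxy-3-C-isopropyl-4-O-(4-methoxybenzyl)-α-D-allopyranoside | CO[C@H]1O[C@H](CO)[C@@H](OCc2ccc(OC)cc2)[C@@H](C(C)C)[C@H]1O[Si](C)(C)C(C)(C)C | intermediate
11 | methyl 2-O-(tert-butyldimethylsilyl)-3,6-dideoxy-6-iodo-3-C-isopropyl-4-O-(4-methoxybenzyl)-α-D-allopyranoside | CO[C@H]1O[C@H](CI)[C@@H](OCc2ccc(OC)cc2)[C@@H](C(C)C)[C@H]1O[Si](C)(C)C(C)(C)C | intermediate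
12 | methyl 2-O-(tert-butyldimethylsilyl)-3,6-dideoxy-3-C-isopropyl-4-O-(4-methoxybenzyl)-α-D-ribo-hex-5-enopyranoside (O2, isopropyl and O4 all cis) | C=C1O[C@H](OC)[C@H](O[Si](C)(C)C(C)(C)C)[C@H](C(C)C)[C@@H]1OCc1ccc(OC)cc1 | intermediate
13 | hemiketal mercurial: hydroxymercuration adduct of 12 with OH on sugar C5 and HgOCOCF3 on sugar C6 (hemiketal hydroxyl drawn axial; not isolated) | CO[C@H]1O[C@](O)(C[Hg]OC(=O)C(F)(F)F)[C@@H](OCc2ccc(OC)cc2)[C@@H](C(C)C)[C@H]1O[Si](C)(C)C(C)(C)C | intermediate
14 | keto aldehyde mercurial: aldehydo-2-O-(tert-butyldimethylsilyl)-3,6-dideoxy-3-C-isopropyl-4-O-(4-methoxybenzyl)-6-(trifluoroacetoxymercurio)-D-ribo-hexos-5-ulose (not isolated) | O=C[C@H](O[Si](C)(C)C(C)(C)C)[C@H](C(C)C)[C@H](OCc1ccc(OC)cc1)C(=O)C[Hg]OC(=O)C(F)(F)F | intermediate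
15 | (2S,3R,4R,5R)-4-[(tert-butyldimethylsilyl)oxy]-5-hydroxy-3-isopropyl-2-[(4-methoxybenzyl)oxy]cyclohexan-1-one (2,3,4-all-cis; 5-OH trans to 4-OTBS) | O=C1C[C@@H](O)[C@H](O[Si](C)(C)C(C)(C)C)[C@H](C(C)C)[C@@H]1OCc1ccc(OC)cc1 | intermediate
16 | 5-O-methanesulfonate of 15 (not isolated) | O=C1C[C@@H](OS(C)(=O)=O)[C@H](O[Si](C)(C)C(C)(C)C)[C@H](C(C)C)[C@@H]1OCc1ccc(OC)cc1 | intermediate
17 | (4S,5R,6S)-4-[(tert-butyldimethylsilyl)oxy]-5-isopropyl-6-[(4-methoxybenzyl)oxy]cyclohex-2-en-1-one (4,5,6-all-cis) | O=C1C=C[C@H](O[Si](C)(C)C(C)(C)C)[C@H](C(C)C)[C@@H]1OCc1ccc(OC)cc1 | intermediate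
18 | (4S,5R,6S)-4-[(tert-butyldimethylsilyl)oxy]-2-(hydroxymethyl)-5-isopropyl-6-[(4-methoxybenzyl)oxy]cyclohex-2-en-1-one | O=C1C(CO)=C[C@H](O[Si](C)(C)C(C)(C)C)[C@H](C(C)C)[C@@H]1OCc1ccc(OC)cc1 | intermediate
19 | (4S,5S,6S)-4-hydroxy-2-(hydroxymethyl)-5-isopropyl-6-[(4-methoxybenzyl)oxy]cyclohex-2-en-1-one | O=C1C(CO)=C[C@H](O)[C@H](C(C)C)[C@@H]1OCc1ccc(OC)cc1 | intermediate
20 | (4S,5S,6S)-2-{[(tert-butyldimethylsilyl)oxy]methyl}-4-hydroxy-5-isopropyl-6-[(4-methoxybenzyl)oxy]cyclohex-2-en-1-one | O=C1C(CO[Si](C)(C)C(C)(C)C)=C[C@H](O)[C@H](C(C)C)[C@@H]1OCc1ccc(OC)cc1 | intermediate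
21 | angelic acid, (2Z)-2-methylbut-2-enoic acid | C/C=C(/C)C(=O)O | starting material
22 | angelic 2,4,6-trichlorobenzoic anhydride (not isolated) | C/C=C(/C)C(=O)OC(=O)c1c(Cl)cc(Cl)cc1Cl | intermediate
23 | (4S,5S,6S)-4-(angeloyloxy)-2-{[(tert-butyldimethylsilyl)oxy]methyl}-5-isopropyl-6-[(4-methoxybenzyl)oxy]cyclohex-2-en-1-one | O=C1C(CO[Si](C)(C)C(C)(C)C)=C[C@H](OC(=O)/C(C)=C\C)[C@H](C(C)C)[C@@H]1OCc1ccc(OC)cc1 | intermediate
24 | (4S,5R,6S)-4-(angeloyloxy)-2-{[(tert-butyldimethylsilyl)oxy]methyl}-6-hydroxy-5-isopropylcyclohex-2-en-1-one | O=C1C(CO[Si](C)(C)C(C)(C)C)=C[C@H](OC(=O)/C(C)=C\C)[C@H](C(C)C)[C@@H]1O | intermediate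
25 | (tert-butyldimethylsilyloxy)acetaldehyde | O=CCO[Si](C)(C)C(C)(C)C | starting material
26 | ethyl 2-(triphenylphosphoranylidene)propanoate | CCOC(=O)C(C)=P(c1ccccc1)(c1ccccc1)c1ccccc1 | starting material
27 | ethyl (2E)-4-[(tert-butyldimethylsilyl)oxy]-2-methylbut-2-enoate | CCOC(=O)/C(C)=C/CO[Si](C)(C)C(C)(C)C | intermediate
28 | (2E)-4-[(tert-butyldimethylsilyl)oxy]-2-methylbut-2-enoic acid | OC(=O)/C(C)=C/CO[Si](C)(C)C(C)(C)C | intermediate
29 | (2E)-4-[(tert-butyldimethylsilyl)oxy]-2-methylbut-2-enoic 2,4,6-trichlorobenzoic anhydride (not isolated) | O=C(OC(=O)c1c(Cl)cc(Cl)cc1Cl)/C(C)=C/CO[Si](C)(C)C(C)(C)C | intermediate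
30 | (4S,5S,6S)-4-(angeloyloxy)-6-{[(2E)-4-[(tert-butyldimethylsilyl)oxy]-2-methylbut-2-enoyl]oxy}-2-{[(tert-butyldimethylsilyl)oxy]methyl}-5-isopropylcyclohex-2-en-1-one | O=C1C(CO[Si](C)(C)C(C)(C)C)=C[C@H](OC(=O)/C(C)=C\C)[C@H](C(C)C)[C@@H]1OC(=O)/C(C)=C/CO[Si](C)(C)C(C)(C)C | intermediate
31 | (1S,5S,6S)-5-{[(2E)-4-hydroxy-2-methylbut-2-enoyl]oxy}-3-(hydroxymethyl)-4-oxo-6-(propan-2-yl)cyclohex-2-en-1-yl (2Z)-2-methylbut-2-enoate (CNP0281432.2; 4S,5S,6S in the ring numbering used here) | C/C=C(/C)C(=O)O[C@H]1C=C(CO)C(=O)[C@@H](OC(=O)/C(C)=C/CO)[C@H]1C(C)C | target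

**Step count and risks**

Total step count: 20. Longest linear sequence: 18 steps (steps 1–16, 19 and 20) from methyl α-D-glucopyranoside; steps 17 and 18 prepare the acid side chain.

Steps most likely to fail:

1. Step 3. The secondary alkyl copper reagent may deliver hydride or chloride (reduction or halohydrin formation) faster than the isopropyl group, and diaxial entry at sugar C3 is slowed by the syn-axial anomeric methoxyl. Fallback: setting out from epoxide 4, CH2=C(CH3)MgBr with catalytic CuI in THF should open the oxirane in the same diaxial sense, since alkenyl copper reagents are smaller, more robust and not prone to reduction pathways. This would give methyl 3-deoxy-3-C-isopropenyl-4,6-O-[(R)-4-methoxybenzylidene]-α-D-altropyranoside F1. Homogeneous hydrogenation of its 1,1-disubstituted alkene with H2 and RhCl(PPh3)3 in benzene/ethanol, which spares the benzylic acetal, returns to the route at 6.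

2. Step 15. Acylation of the hindered allylic hydroxyl may be slow at the temperature needed, giving time for Z to E isomerisation of the angeloyl unit or for amine-induced isomerisation of the γ-hydroxy enone. Fallback: setting out from alcohol 20, esterification with 2-[bis(2,2,2-trifluoroethoxy)phosphoryl]propanoic acid (DCC, DMAP, CH2Cl2, 0 °C) would give the 4-O-{2-[bis(2,2,2-trifluoroethoxy)phosphoryl]propanoyl} derivative of 20 F3 (both epimers at the phosphorus-bearing carbon). A Still–Gennari olefination (KN(SiMe3)2, 18-crown-6, THF, −78 °C, then acetaldehyde) then builds the Z-trisubstituted enoate on the substrate and rejoins the route at 23.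

3. Step 12. Conjugate addition of the catalyst to C3 next to the bulky silyloxy group may be slow, so that the enone stays long in a basic aqueous medium and C6 epimerises or the material decomposes. Fallback: setting out from enone 17, α-iodination with I2 and pyridine in CH2Cl2 should give (4R,5R,6S)-4-[(tert-butyldimethylsilyl)oxy]-2-iodo-5-isopropyl-6-[(4-methoxybenzyl)oxy]cyclohex-2-en-1-one F2. Stille coupling with Bu3SnCH2OH and Pd(PPh3)4 in dioxane at 80 °C installs the hydroxymethyl group under neutral conditions and returns to the route at 18.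

Further compounds
F1 | step 3 | methyl 3-deoxy-3-C-isopropenyl-4,6-O-[(R)-4-methoxybenzylidene]-α-D-altropyranoside | CO[C@H]1O[C@@H]2CO[C@@H](c3ccc(OC)cc3)O[C@H]2[C@@H](C(C)=C)[C@@H]1O
F2 | step 12 | (4R,5R,6S)-4-[(tert-butyldimethylsilyl)oxy]-2-iodo-5-isopropyl-6-[(4-methoxybenzyl)oxy]cyclohex-2-en-1-one | O=C1C(I)=C[C@H](O[Si](C)(C)C(C)(C)C)[C@H](C(C)C)[C@@H]1OCc1ccc(OC)cc1
F3 | step 15 | (1S,5S,6S)-3-{[(tert-butyldimethylsilyl)oxy]methyl}-5-[(4-methoxybenzyl)oxy]-4-oxo-6-isopropylcyclohex-2-en-1-yl 2-[bis(2,2,2-trifluoroethoxy)phosphoryl]propanoate (both epimers at the phosphorus-bearing carbon) | O=C1C(CO[Si](C)(C)C(C)(C)C)=C[C@H](OC(=O)C(C)P(=O)(OCC(F)(F)F)OCC(F)(F)F)[C@H](C(C)C)[C@@H]1OCc1ccc(OC)cc1
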